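The daucane is numbered so that C1 carries the angular methyl, C4 the hydroxyl and isopropyl, C5 is the ring-fusion CH, C6 the acyloxy carbon and C8–C9 the oxirane. Ring A is C1–C5 and ring B is C1, C5–C10. The route rests on the C1–C10 bond. C1 is the β-carbon of a ring A enone (C4=O) and C10 the β-carbon of a vinyl ketone (C8=O), linked through C5–C6–C7. One cathodic β,β-coupling therefore closes ring B, creates quaternary C1 and the C5 fusion centre, and leaves two ketones as handles. Its precursor is 3-methylcyclopent-2-enone bearing at C5 a (6R)-silyloxy chain that ends in the vinyl ketone.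

Key step: step 6

Remarks on the chemistry
- Faces: β is the face that carries the C1 methyl. The target has 1β-CH3, 5α-H (trans fusion), 4β-OH/4α-isopropyl, 6β-acyloxy and an 8α,9α-oxirane.
- Oxirane: an oxirane on a seven-membered ring can only be cis-fused, and the target SMILES places its oxygen on the α face. It is therefore made by direct epoxidation of the Δ8(9) alkene; closure of a cis-diol monosulfonate with inversion would require a trans-fused oxirane and is not used.
- C5: with C6–O on the β face, C1–CH3 and C6–O are syn-diaxial in the trans-fused C4 ketone and H5 is antiperiplanar to C6–O. This ketone is therefore taken as the kinetic epimer and is kept away from base until C4 is quaternised.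
- Precursor design: O6 is carried as a triisopropylsilyl ether. It is non-chelating, stable to the cathodic medium and to later alkoxide-induced silyl migration, and it is a larger axial shield for C5 and C4.
- Ketone differentiation: the unhindered C8 ketone is masked as a dimethyl ketal before the C4 addition.
- Assumption: the (S)-tryptophan-derived boron catalyst is taken to give the (R)-carbinol in step 4; if the sense is opposite, its enantiomer is used.

Step 1
Reactants: 1 3-methylcyclopent-2-en-1-one; 2 bromine
Product: 4 2-bromo-3-methylcyclopent-2-en-1-one, via 2,3-dibromo-3-methylcyclopentanone 3 (not isolated)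
Conditions: Br2, CH2Cl2, 0 °C; then Et3N, 0 °C → rt
Reagents that add atoms: bromine BrBr
Why: Bromine addition to the enone followed by amine-induced loss of HBr (α-bromination of an enone) should give the 2-bromo enone, with no stereocentre remaining.

Step 2
Reactants: 4 2-bromo-3-methylcyclopent-2-en-1-one; 5 ethane-1,2-diol
Product: 6 6-bromo-7-methyl-1,4-dioxaspiro[4.4]non-6-ene
Conditions: HOCH2CH2OH, TsOH·H2O (cat.), benzene, reflux, water separator
Reagents that add atoms: ethane-1,2-diol OCCO
Why: Acid-catalysed ketalisation with azeotropic removal of water masks the carbonyl, and the vinylic bromine keeps the double bond in place.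

Step 3
Reactants: 6 6-bromo-7-methyl-1,4-dioxaspiro[4.4]non-6-ene; 7 N,N-dimethylformamide
Product: 9 7-methyl-1,4-dioxaspiro[4.4]non-6-ene-6-carbaldehyde, via vinyllithium 8 (not isolated)
Conditions: n-BuLi, THF, −78 °C; DMF, −78 → 0 °C; aq. NH4Cl
Reagents that add atoms: N,N-dimethylformamide CN(C)C=O
Why: Bromine–lithium exchange gives the α-keto vinyl anion equivalent, which is formylated by the formamide.

Step 4
Reactants: 9 7-methyl-1,4-dioxaspiro[4.4]non-6-ene-6-carbaldehyde; 10 2-(trimethylsilyloxy)buta-1,3-diene
Product: 12 (5R)-5-hydroxy-5-(7-methyl-1,4-dioxaspiro[4.4]non-6-en-6-yl)pent-1-en-3-one, via trimethylsilyl ether 11 (not isolated)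
Conditions: B-n-butyl-1,3,2-oxazaborolidin-5-one of N-tosyl-(S)-tryptophan (20 mol %), EtCN, −78 °C; then HF·pyridine, pyridine, THF, 0 °C
Reagents that add atoms: 2-(trimethylsilyloxy)buta-1,3-diene C=CC(=C)O[Si](C)(C)C
Why: In this catalytic enantioselective Mukaiyama aldol addition the chiral boron Lewis acid binds the aldehyde and exposes one carbonyl face to the silyl dienol ether, so C6 (R) is set by catalyst control, and buffered fluoride then frees the hydroxyl without touching the ketal.

Step 5
Reactants: 12 (5R)-5-hydroxy-5-(7-methyl-1,4-dioxaspiro[4.4]non-6-en-6-yl)pent-1-en-3-one; 13 triisopropylsilyl trifluoromethanesulfonate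
Product: 15 3-methyl-2-[(1R)-3-oxo-1-(triisopropylsilyloxy)pent-4-en-1-yl]cyclopent-2-en-1-one, via silyl ether ketal 14 (not isolated)
Conditions: iPr3SiOTf, 2,6-lutidine, CH2Cl2, −78 → 0 °C; then 10% aq. oxalic acid, SiO2, CH2Cl2, rt
Reagents that add atoms: triisopropylsilyl trifluoromethanesulfonate CC(C)[Si](C(C)C)(C(C)C)OS(=O)(=O)C(F)(F)F; water O
Why: O-Silylation with a silyl triflate and a hindered non-nucleophilic base is followed by mild acid hydrolysis of the labile enone ketal, and C6 is not touched.

Step 6
Reactants: 15 3-methyl-2-[(1R)-3-oxo-1-(triisopropylsilyloxy)pent-4-en-1-yl]cyclopent-2-en-1-one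
Product: 17 trans-fused 1β-methyl-6β-(triisopropylsilyloxy)-5α-H-hydroazulene-4,8-dione (daucane numbering), via C4 enol 16 (not isolated)
Conditions: Hg pool cathode, Pt anode, divided cell, −1.6 V vs SCE; MeCN/aq. KH2PO4–K2HPO4 buffer pH 7 (4:1), 0.2 M Et4NOTs, 5 mM 15, 0 °C
Reagents that add atoms: none
Why: Proposed new method: one-electron reduction of the vinyl ketone, the less substituted and more easily reduced enone, gives an oxyallyl radical anion whose terminus C10 adds as a nucleophilic radical to the electrophilic β-carbon C1 of the cyclopentenone, and the C5 α-keto radical so formed takes the second electron and two protons; the closest known reaction is the electroreductive hydrocyclisation of tethered bis-enones, so far shown only for smaller rings without quaternary centres. Ring B closes in the 7-endo-trig mode, which polarity matching favours over 6-exo attack at C5. C1 is controlled by the C6 stereocentre: in the reacting rotamer C6–H lies in the enone plane beside the C4 carbonyl oxygen, the non-chelating silyloxy group and the C7 chain straddle that plane, and C10 is delivered anti to the silyloxy group, which leaves the methyl and the silyloxy group syn. C5 is controlled in the ketonisation of the C4 enol 16, where the proton should enter axially, anti to the axial C1 methyl and C6 silyloxy groups, to give the trans fusion under kinetic control. The step needs the C5 enolate to be protonated faster than the antiperiplanar silyloxy group departs, which the phosphate buffer as a fast oxygen acid should secure, and it needs high dilution to suppress hydrodimerisation.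

Step 7
Reactants: 17 trans-fused silyloxy dione; 18 methoxytrimethylsilane
Product: 19 C8 dimethyl ketal of 17 (C4 ketone free)
Conditions: MeOSiMe3, Me3SiOTf (cat.), CH2Cl2, −78 °C; pyridine quench
Reagents that add atoms: methoxytrimethylsilane CO[Si](C)(C)C
Why: Silyl triflate-catalysed acetalisation with an alkoxysilane under cold, non-basic conditions should react at the unhindered C8 cycloheptanone and spare the congested C4 ketone, the base-labile C5 centre and the silyl ether.

Step 8
Reactants: 19 C8 dimethyl ketal; 20 isopropylmagnesium chloride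
Product: 22 4β-hydroxy-4α-isopropyl-6β-(triisopropylsilyloxy) C8 ketone, via ketal carbinol 21 (not isolated)
Conditions: iPrMgCl, CeCl3, THF, −78 °C; then 10% aq. oxalic acid, THF, 0 °C → rt
Reagents that add atoms: isopropylmagnesium chloride CC(C)[Mg]Cl; water O
Why: The weakly basic organocerium reagent adds 1,2 to the hindered, enolisable C4 ketone from the α face, anti to the axial C1 methyl and the C6 silyloxy-bearing carbon, which sets C4 (4β-OH, 4α-isopropyl), and the dilute acid work-up hydrolyses the dimethyl ketal.

Step 9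
Reactants: 22 hydroxy ketone; 23 N-phenylbis(trifluoromethanesulfonimide)
Product: 25 Δ8(9) enol triflate, via dilithium enolate alkoxide 24 (not isolated)
Conditions: LiN(iPr)2 (2.2 equiv), THF, −78 °C; PhNTf2, −78 → 0 °C; aq. NH4Cl
Reagents that add atoms: N-phenylbis(trifluoromethanesulfonimide) O=S(=O)(N(c1ccccc1)S(=O)(=O)C(F)(F)F)C(F)(F)F
Why: In this kinetic enolisation and O-triflation the hindered amide should remove a proton from the remote C9 methylene and not from C7, which sits next to the carbon bearing the axial silyloxy group, so the enol triflate forms towards C9.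

Step 10
Reactants: 25 Δ8(9) enol triflate; 26 methylzinc chloride
Product: 27 8-methyl Δ8(9) alkene (4β-OH, 6β-OSi(iPr)3)
Conditions: MeZnCl, Pd(PPh3)4 (5 mol %), THF, rt → 50 °C
Reagents that add atoms: methylzinc chloride C[Zn]Cl
Why: Palladium-catalysed Negishi cross-coupling of the enol triflate installs the C8 methyl without moving the double bond.

Step 11
Reactants: 27 8-methyl Δ8(9) alkene
Product: 28 4β,6β-diol (dauc-8-ene-4β,6β-diol skeleton)
Conditions: Bu4NF, THF, rt → 50 °C
Reagents that add atoms: none
Why: Fluoride-mediated desilylation frees the secondary C6 hydroxyl.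

Step 12
Reactants: 29 4-acetoxy-3-methoxybenzoic acid; 30 oxalyl chloride
Product: 31 4-acetoxy-3-methoxybenzoyl chloride
Conditions: (COCl)2, DMF (cat.), CH2Cl2, 0 °C → rt
Reagents that add atoms: oxalyl chloride O=C(Cl)C(=O)Cl
Why: Acid chloride formation through the chloroiminium catalyst proceeds with the phenol masked as its acetate.

Step 13
Reactants: 28 4β,6β-diol; 31 4-acetoxy-3-methoxybenzoyl chloride
Product: 32 6β-(4-acetoxy-3-methoxybenzoyloxy) alkene
Conditions: Et3N, DMAP, CH2Cl2, 0 → 40 °C
Reagents that add atoms: 4-acetoxy-3-methoxybenzoyl chloride COc1cc(C(=O)Cl)ccc1OC(C)=O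
Why: Acylation under nucleophilic catalysis esterifies the secondary C6 hydroxyl, while the tertiary C4 hydroxyl is inert.

Step 14
Reactants: 32 6β-aroyloxy alkene; 33 3-chloroperoxybenzoic acid
Product: 34 8α,9α-epoxide with the phenol still acetylated
Conditions: mCPBA, NaHCO3, CH2Cl2, 0 °C
Reagents that add atoms: 3-chloroperoxybenzoic acid OOC(=O)c1cccc(Cl)c1
Why: In this Prilezhaev epoxidation the peracid should approach the trisubstituted alkene from the α face, because the β face is blocked by the axial C1 methyl and the axial C6 aroyloxy group, which sets C8 and C9 together as the cis-fused α-oxirane.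

Step 15
Reactants: 34 epoxy ester acetate
Product: 35 target, CNP0254293.2
Conditions: NH3 (7 M in MeOH), 0 °C
Reagents that add atoms: none
Why: Ammonolysis cleaves the phenolic acetate far faster than the hindered alkyl aryl ester or the oxirane.

Compound list
1 | 3-methylcyclopent-2-en-1-one | CC1=CC(=O)CC1 | starting material
2 | bromine | BrBr | starting material
3 | 2,3-dibromo-3-methylcyclopentan-1-one (racemic, not isolated) | CC1(Br)CCC(=O)C1Br | intermediate
4 | 2-bromo-3-methylcyclopent-2-en-1-one | CC1=C(Br)C(=O)CC1 | intermediate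
5 | ethane-1,2-diol | OCCO | starting material
6 | 6-bromo-7-methyl-1,4-dioxaspiro[4.4]non-6-ene | CC1=C(Br)C2(CC1)OCCO2 | intermediate
7 | N,N-dimethylformamide | CN(C)C=O | starting material
8 | (7-methyl-1,4-dioxaspiro[4.4]non-6-en-6-yl)lithium (not isolated) | CC1=C([Li])C2(CC1)OCCO2 | intermediate
9 | 7-methyl-1,4-dioxaspiro[4.4]non-6-ene-6-carbaldehyde | CC1=C(C=O)C2(CC1)OCCO2 | intermediate
10 | 2-(trimethylsilyloxy)buta-1,3-diene | C=CC(=C)O[Si](C)(C)C | starting material
11 | (5R)-5-(7-methyl-1,4-dioxaspiro[4.4]non-6-en-6-yl)-5-(trimethylsilyloxy)pent-1-en-3-one (not isolated) | C=CC(=O)C[C@@H](O[Si](C)(C)C)C1=C(C)CCC12OCCO2 | intermediate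
12 | (5R)-5-hydroxy-5-(7-methyl-1,4-dioxaspiro[4.4]non-6-en-6-yl)pent-1-en-3-one | C=CC(=O)C[C@@H](O)C1=C(C)CCC12OCCO2 | intermediate
13 | triisopropylsilyl trifluoromethanesulfonate | CC(C)[Si](C(C)C)(C(C)C)OS(=O)(=O)C(F)(F)F | starting material
14 | (5R)-5-(7-methyl-1,4-dioxaspiro[4.4]non-6-en-6-yl)-5-(triisopropylsilyloxy)pent-1-en-3-one (not isolated) | C=CC(=O)C[C@@H](O[Si](C(C)C)(C(C)C)C(C)C)C1=C(C)CCC12OCCO2 | intermediate
15 | 3-methyl-2-[(1R)-3-oxo-1-(triisopropylsilyloxy)pent-4-en-1-yl]cyclopent-2-en-1-one (key-step precursor) | C=CC(=O)C[C@@H](O[Si](C(C)C)(C(C)C)C(C)C)C1=C(C)CCC1=O | intermediate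
16 | C4 enol of the cyclised 8-ketone, 1β-CH3, 6β-OSi(iPr)3 (not isolated) | CC(C)[Si](C(C)C)(C(C)C)O[C@@H]1CC(=O)CC[C@@]2(C)CCC(O)=C12 | intermediate
17 | trans-fused hydroazulene-4,8-dione, 1β-CH3, 5α-H, 6β-OSi(iPr)3 (key-step product) | CC(C)[Si](C(C)C)(C(C)C)O[C@@H]1CC(=O)CC[C@@]2(C)CCC(=O)[C@H]12 | intermediate
18 | methoxytrimethylsilane | CO[Si](C)(C)C | starting material
19 | 8,8-dimethoxy-4-ketone, 1β-CH3, 5α-H, 6β-OSi(iPr)3 | CC(C)[Si](C(C)C)(C(C)C)O[C@@H]1CC(OC)(OC)CC[C@@]2(C)CCC(=O)[C@H]12 | intermediate
20 | isopropylmagnesium chloride | CC(C)[Mg]Cl | starting material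
21 | 8,8-dimethoxy-4β-hydroxy-4α-isopropyl compound (not isolated) | CC(C)[Si](C(C)C)(C(C)C)O[C@@H]1CC(OC)(OC)CC[C@@]2(C)CC[C@@](O)(C(C)C)[C@H]12 | intermediate
22 | 4β-hydroxy-4α-isopropyl-6β-(triisopropylsilyloxy)-8-ketone | CC(C)[Si](C(C)C)(C(C)C)O[C@@H]1CC(=O)CC[C@@]2(C)CC[C@@](O)(C(C)C)[C@H]12 | intermediate
23 | N-phenylbis(trifluoromethanesulfonimide) | O=S(=O)(N(c1ccccc1)S(=O)(=O)C(F)(F)F)C(F)(F)F | starting material
24 | dilithium C8(9)-enolate C4-alkoxide of 22 (not isolated) | CC(C)[Si](C(C)C)(C(C)C)O[C@@H]1CC(O[Li])=CC[C@@]2(C)CC[C@@](O[Li])(C(C)C)[C@H]12 | intermediate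
25 | Δ8(9) enol triflate | CC(C)[Si](C(C)C)(C(C)C)O[C@@H]1CC(OS(=O)(=O)C(F)(F)F)=CC[C@@]2(C)CC[C@@](O)(C(C)C)[C@H]12 | intermediate
26 | methylzinc chloride | C[Zn]Cl | starting material
27 | 8-methyl Δ8(9) alkene, 4β-OH, 6β-OSi(iPr)3 | CC(C)[Si](C(C)C)(C(C)C)O[C@@H]1CC(C)=CC[C@@]2(C)CC[C@@](O)(C(C)C)[C@H]12 | intermediate
28 | 4β,6β-diol with 8-methyl Δ8(9) alkene | O[C@@H]1CC(C)=CC[C@@]2(C)CC[C@@](O)(C(C)C)[C@H]12 | intermediate
29 | 4-acetoxy-3-methoxybenzoic acid | COc1cc(C(=O)O)ccc1OC(C)=O | starting material
30 | oxalyl chloride | O=C(Cl)C(=O)Cl | starting material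
31 | 4-acetoxy-3-methoxybenzoyl chloride | COc1cc(C(=O)Cl)ccc1OC(C)=O | intermediate
32 | 6β-(4-acetoxy-3-methoxybenzoyloxy)-4β-hydroxy Δ8(9) alkene | COc1cc(C(=O)O[C@@H]2CC(C)=CC[C@@]3(C)CC[C@@](O)(C(C)C)[C@H]23)ccc1OC(C)=O | intermediate
33 | 3-chloroperoxybenzoic acid | OOC(=O)c1cccc(Cl)c1 | starting material
34 | 8α,9α-epoxy 6β-(4-acetoxy-3-methoxybenzoate) | COc1cc(C(=O)O[C@@H]2C[C@@]3(C)O[C@H]3C[C@@]3(C)CC[C@@](O)(C(C)C)[C@H]23)ccc1OC(C)=O | intermediate
35 | CNP0254293.2, 8α,9α-epoxy-4β-hydroxy-6β-vanilloyloxy daucane | COc1cc(C(=O)O[C@@H]2C[C@@]3(C)O[C@H]3C[C@@]3(C)CC[C@@](O)(C(C)C)[C@H]23)ccc1O | target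

Total step count: 15. Longest linear sequence: 14 (steps 1–11 and 13–15; step 12 is a one-step branch).

Steps most likely to fail

Step 6. What may go wrong: two-electron saturation or intermolecular hydrodimerisation of the vinyl ketone outrunning the slow 7-endo attack on the fully substituted C1; expulsion of the silyloxy group from the C5 enolate; or attack through the other C5–C6 rotamer (C6–H beside the C1 methyl), which would deliver C10 to the wrong face of C1. The fallback uses known chemistry, sets out from 15 and returns at 17. Irradiation of 15 (350 nm, Pyrex, CH2Cl2, −40 °C) should give, by intramolecular enone–alkene [2+2] photocycloaddition in the usual 1,5-closure sense (C5–C9 first, then C1–C10), the cyclobutane photoadduct F1. Its C5–C9 bond lies between the two carbonyl groups. Reductive cleavage of this strained 1,4-diketone bond with SmI2 in THF–MeOH at −78 °C, with protonation at C9 and C5, should return the dione 17.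

Step 8. What may go wrong: β-hydride transfer from the isopropyl reagent, or enolisation followed by loss of the silyloxy group, competing with addition at the congested C4 carbonyl. The fallback sets out from 19 and returns at 21. Addition of 2-propenylmagnesium bromide with CeCl3 (THF, −78 °C), an sp2 nucleophile that is smaller and does not reduce by β-hydride transfer, should give the isopropenyl carbinol F2 from the same α face. Hydrogenation of its 1,1-disubstituted alkene (H2, RhCl(PPh3)3, benzene, rt) gives the ketal carbinol 21, which is hydrolysed to 22 as in step 8.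

Step 9. What may go wrong: proton removal at C7 instead of C9, leading to the regioisomeric enol triflate or to loss of the silyloxy group. The fallback sets out from 22 and returns at 27, bypassing 25. Condensation with 2,4,6-triisopropylbenzenesulfonohydrazide (THF, rt) should give the C8 arylsulfonylhydrazone F3, formed anti to the hindered C7 side. In a Shapiro reaction (n-BuLi, THF/TMEDA, −78 → 0 °C) the C9 proton syn to the sulfonamide nitrogen is removed, and loss of sulfinate and dinitrogen gives the C8 vinyllithium F4. Quenching with iodomethane at −78 °C gives alkene 27.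

Further compounds
F1 | step 6 | cyclobutane photoadduct of 15 with C1–C10 and C5–C9 bonds, 1β-CH3, 6β-OSi(iPr)3 | O=C1CC[C@]2(C)C[C@H]3C(=O)C[C@@H](O[Si](C(C)C)(C(C)C)C(C)C)[C@@]123
F2 | step 8 | 8,8-dimethoxy-4β-hydroxy-4α-(prop-1-en-2-yl) compound | CC(C)[Si](C(C)C)(C(C)C)O[C@@H]1CC(OC)(OC)CC[C@@]2(C)CC[C@@](O)(C(C)=C)[C@H]12
F3 | step 9 | C8 2,4,6-triisopropylbenzenesulfonylhydrazone of 22 | CC(C)[Si](C(C)C)(C(C)C)O[C@@H]1CC(=NNS(=O)(=O)c3c(C(C)C)cc(C(C)C)cc3C(C)C)CC[C@@]2(C)CC[C@@](O)(C(C)C)[C@H]12
F4 | step 9 | C8 vinyllithium (Δ8(9)) lithium C4-alkoxide | CC(C)[Si](C(C)C)(C(C)C)O[C@@H]1CC([Li])=CC[C@@]2(C)CC[C@@](O[Li])(C(C)C)[C@H]12
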